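The reagent reaches these flasks through the gas, and you want to know how the starting material divides between target and isomer of the product.

| setting | Saturday's | Wednesday's | Thursday's | Sunday's |
|---|---|---|---|---|
| starting material | 0.0050 M | 0.0050 M | 0.0050 M | 0.0050 M |
| gas | 0.47 mM (held) | 0.47 mM (held) | 0.47 mM (held) | 0.47 mM (held) |
| temperature | 50 °C |  | 65 °C | 35 °C |
| time | 50 s | 50 s | 50 s | 50 s |
| remark |  | at 35 °C until 10 s, from then on at 65 °C |  |  |

    starting material + reagent ⇌ target (K1 = 3400 M⁻¹, k1 = 1100 M⁻¹ s⁻¹, Ea1 = 38.0 kJ mol⁻¹, ΔH1 = −9.00 kJ mol⁻¹)
    starting material + reagent ⇌ isomer of the product (K2 = 5900 M⁻¹, k2 = 700 M⁻¹ s⁻¹, Ea2 = 36.0 kJ mol⁻¹, ΔH2 = −10.0 kJ mol⁻¹)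
    2 reagent → self-condensation product (k3 = 200 M⁻¹ s⁻¹, Ea3 = 36.0 kJ mol⁻¹)
    gas ⇌ reagent, rate k4*(csat - [reagent]) (k4 = 3.0 s⁻¹, csat = 0.47 mM)
    (constants at 50 °C)

- a doubled species enters its step squared and goes two at a time
- at the start none of reagent is dissolved
- at 50 °C the constants are as listed, elsewhere as the activation energies and enthalpies make them

1. which flask leads in share of target in all that became target or isomer of the product ("all alike" within 1.5 percentage points) (Saturday's / Wednesday's / Thursday's / Sunday's / all alike)
2. share of target in all that became target or isomer of the product, Saturday's
3. share of target in all that became target or isomer of the product, Wednesday's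
4. share of target in all that became target or isomer of the product, Thursday's
5. share of target in all that became target or isomer of the product, Sunday's

Here is my own reckoning for Saturday's flask, from the fastest event to the slowest.

1. The charged starting material would use up dissolved reagent in about 0.111 s, and the gas would fill the liquid with reagent in about 0.333 s, so the starting material is the quicker of the two.

2. Because the gas is the slower of the two, reagent stays below its saturation level early on, and uptake runs at no more than the gas supply of 1.41 mM s⁻¹. At first the rate constants divide it, so the target gets 61.1%. This is kinetic control.

3. Target falls back to starting material and reagent in about 3.09 s, and at that full supply the gas needs about 3.55 s to bring as much reagent as the charge of starting material.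

4. Self-condensation would halve the reagent in 5.32 s by this step alone, but the gas refills faster than that. Once the two reversible steps stand still, you can find the reagent level by going round twice. Putting in the saturation level 0.47 mM gives 0.441 mM, and putting that back gives 0.444 mM.

5. Isomer of the product falls back in about 8.43 s, the slowest of these times. The 50 s of the run holds 5.93 of them, so I expect thermodynamic control at the reading. Both steps use the same pair, so the reagent level cancels from their ratio. Then 3400 M⁻¹ over the sum of 3400 M⁻¹ and 5900 M⁻¹ gives 36.6%. This is the resting share, the target's share once both steps stand still.

6. Each equilibrium constant moves with its own enthalpy. The resting share is therefore 36.9% at 65 °C, for Thursday's flask and for Wednesday's after its change, and 36.1% at 35 °C, for Sunday's flask. These stand 0.8 percentage points apart and the margin is 1.5 points, so I commit to all alike.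

7. The forecast also says all alike, with 36.6% for Saturday's, 36.9% for Wednesday's, 36.9% for Thursday's and 36.7% for Sunday's, and it calls the split “barely temperature-dependent”.

8. The simulation gives all alike, and Saturday's flask reads 36.6% against its resting share of 36.6%. Wednesday's reads 36.9%, Thursday's 36.9% and Sunday's 36.7%. The time of reading is what would have to change: Saturday's answer has moved by 5 points at 11.5 s. Wednesday's flask, read at 12 s, stands at 42.5%, which is 5.6 points above its resting share of 36.9%.

All constants were drawn at random within sensible limits; the flask was simulated.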